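**Retrosynthetic overview**
- Kazinol J ⇐ its tris(methoxymethyl) ether; the three acetals come off in the last step.
- Key disconnection: the ArB–CH2|CH2 bond of the propane tether. The ring B aldehyde carbon is used as a benzyl carbanion (N–H hydrazone, loss of N2, nickel catalysis) and joined to the primary bromide of a ring A phenethyl unit; both carbons are normally electrophiles.
- Ring B aldehyde ⇐ double Stille prenylation of 2,3-dibromo-4,5-bis(methoxymethoxy)benzaldehyde ⇐ vanillin (dibromination, selective O-demethylation, MOM protection).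
- Ring A bromide ⇐ 4-bromo-3-methoxyphenol (MOM ether, then one-flask Br/Li exchange, oxirane opening, mesylation and bromide displacement).
- No ring is formed: both benzene rings are bought.

Assumption: Kazinol J has no stereocentre and no stereogenic double bond, so the "single enantiomer" is the achiral compound itself and no step has to set configuration.

**Step 1**
Reactants: 1 vanillin (4-hydroxy-3-methoxybenzaldehyde)
Product: 2 2,3-dibromo-4-hydroxy-5-methoxybenzaldehyde (5,6-dibromovanillin)
Conditions: Br2 (2.3 equiv), Fe powder (5 mol %), AcOH, 20 → 60 °C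
Reagents that add atoms: bromine, BrBr
Why: Electrophilic aromatic bromination goes first ortho to the free phenol and then, with FeBr3 formed in the flask, para to the methoxy group, which is the known double bromination of vanillin.

**Step 2**
Reactants: 2 2,3-dibromo-4-hydroxy-5-methoxybenzaldehyde
Product: 3 2,3-dibromo-4,5-dihydroxybenzaldehyde
Conditions: AlCl3 (1.2 equiv), pyridine (4.4 equiv), CH2Cl2, 40 °C; then 2 M HCl
Reagents that add atoms: none
Why: Lewis-acid ether cleavage of a guaiacol: AlCl3 chelates the phenoxide and the neighbouring methoxy oxygen, so chloride removes only this methyl group and the aldehyde and aryl bromides are untouched.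

**Step 3**
Reactants: 3 2,3-dibromo-4,5-dihydroxybenzaldehyde
Product: 4 2,3-dibromo-4,5-bis(methoxymethoxy)benzaldehyde
Conditions: NaH (2.5 equiv), MOMCl (2.6 equiv), DMF, 0 → 20 °C
Reagents that add atoms: chloromethyl methyl ether (MOMCl), COCCl
Why: Williamson-type O-alkylation of the catecholate gives a bis-acetal that is stable to palladium, hydrazine, base and nickel.

**Step 4**
Reactants: 4 2,3-dibromo-4,5-bis(methoxymethoxy)benzaldehyde
Product: 5 4,5-bis(methoxymethoxy)-2,3-bis(3-methylbut-2-en-1-yl)benzaldehyde
Conditions: tributyl(3-methylbut-2-en-1-yl)stannane (2.6 equiv), Pd(PPh3)4 (10 mol %), DMF, 100 °C, degassed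
Reagents that add atoms: tributyl(3-methylbut-2-en-1-yl)stannane, CCCC[Sn](CCCC)(CCCC)CC=C(C)C
Why: Double Stille cross-coupling in which zerovalent palladium inserts first into the bromide ortho to the formyl group and then into its neighbour, the aryl(allyl)palladium intermediates eliminate at the unsubstituted allyl terminus to give linear prenyl groups, and the neutral conditions spare aldehyde and acetals.

**Step 5**
Reactants: 6 4-bromo-3-methoxyphenol
Product: 7 1-bromo-2-methoxy-4-(methoxymethoxy)benzene
Conditions: NaH (1.2 equiv), MOMCl (1.2 equiv), THF, 0 → 20 °C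
Reagents that add atoms: chloromethyl methyl ether (MOMCl), COCCl
Why: Williamson O-alkylation masks the phenol so that it survives the organolithium and cannot later displace the side-chain bromide through the ring.

**Step 6**
Reactants: 7 1-bromo-2-methoxy-4-(methoxymethoxy)benzene
Product: 11 1-(2-bromoethyl)-2-methoxy-4-(methoxymethoxy)benzene, via aryllithium 8 (not isolated), via lithium alkoxide 9 (not isolated), via mesylate 10 (not isolated)
Conditions: t-BuLi (2.05 equiv), THF, −78 °C; oxirane (1.5 equiv, THF solution), −78 → 0 °C, then N2 purge; Ms2O (1.3 equiv), 0 °C; LiBr (4 equiv), 60 °C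
Reagents that add atoms: oxirane (ethylene oxide), C1CO1; lithium bromide, [Li+].[Br-]; into the intermediates only: tert-butyllithium, [Li]C(C)(C)C (lithium of 8 and 9); methanesulfonic anhydride, CS(=O)(=O)OS(C)(=O)=O (mesyl group of 10)
Why: Bromine–lithium exchange, SN2 opening of the epoxide by the aryllithium, O-sulfonylation of the lithium alkoxide and Finkelstein-type SN2 displacement by bromide are each fast and mutually compatible, so the two-carbon arm is added in one flask.

**Step 7**
Reactants: 5 4,5-bis(methoxymethoxy)-2,3-bis(3-methylbut-2-en-1-yl)benzaldehyde; 11 1-(2-bromoethyl)-2-methoxy-4-(methoxymethoxy)benzene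
Product: 13 1-{3-[2-methoxy-4-(methoxymethoxy)phenyl]propyl}-4,5-bis(methoxymethoxy)-2,3-bis(3-methylbut-2-en-1-yl)benzene, via hydrazone 12 (not isolated)
Conditions: N2H4·H2O (1.2 equiv), THF, 20 °C, concentrate and dry by toluene azeotrope; then 11 (1.5 equiv), Ni(cod)2 (10 mol %), PMe3 (20 mol %), K3PO4 (2 equiv), 4 Å MS, THF, 60 °C
Reagents that add atoms: hydrazine hydrate, NN.O (its two nitrogen atoms sit in 12 and leave as N2 on the way to 13)
Why: Proposed new method: the N–H hydrazone 12 serves as a benzyl-carbanion equivalent in a nickel-catalysed, N2-releasing C(sp3)–C(sp3) coupling with bromide 11 — oxidative addition of 11 to zerovalent nickel gives an alkylnickel bromide, K3PO4 exchanges bromide for the deprotonated hydrazone bound through nitrogen, a 1,3-shift of nickel from nitrogen to carbon with loss of N2 (the Wolff–Kishner driving force) gives a benzyl(alkyl) divalent nickel species, and reductive elimination forms the bond without creating a stereocentre; the closest known reaction type is the nickel-catalysed cross-coupling of aldehyde N–H hydrazones (carbonyl umpolung) with aryl and simple alkyl halides, here extended to a β-aryl bromide and a hindered, electron-rich hydrazone.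

**Step 8**
Reactants: 13 1-{3-[2-methoxy-4-(methoxymethoxy)phenyl]propyl}-4,5-bis(methoxymethoxy)-2,3-bis(3-methylbut-2-en-1-yl)benzene
Product: 14 Kazinol J, 5-[3-(4-hydroxy-2-methoxyphenyl)propyl]-3,4-bis(3-methylbut-2-en-1-yl)benzene-1,2-diol
Conditions: HCl (1.25 M in MeOH), degassed, 20 → 35 °C; NaHCO3 work-up under N2
Reagents that add atoms: none
Why: Acid-catalysed transacetalisation with methanol removes all three MOM groups as dimethoxymethane under conditions mild enough that the prenyl groups do not cyclise onto the ortho hydroxyl and the aryl methyl ether stays.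

**Compound list**
1 | vanillin (4-hydroxy-3-methoxybenzaldehyde) | COc1cc(C=O)ccc1O | starting material
2 | 2,3-dibromo-4-hydroxy-5-methoxybenzaldehyde | O=Cc1cc(OC)c(O)c(Br)c1Br | intermediate
3 | 2,3-dibromo-4,5-dihydroxybenzaldehyde | O=Cc1cc(O)c(O)c(Br)c1Br | intermediate
4 | 2,3-dibromo-4,5-bis(methoxymethoxy)benzaldehyde | O=Cc1cc(OCOC)c(OCOC)c(Br)c1Br | intermediate
5 | 4,5-bis(methoxymethoxy)-2,3-bis(3-methylbut-2-en-1-yl)benzaldehyde | O=Cc1cc(OCOC)c(OCOC)c(CC=C(C)C)c1CC=C(C)C | intermediate
6 | 4-bromo-3-methoxyphenol | COc1cc(O)ccc1Br | starting material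
7 | 1-bromo-2-methoxy-4-(methoxymethoxy)benzene | COc1cc(OCOC)ccc1Br | intermediate
8 | [2-methoxy-4-(methoxymethoxy)phenyl]lithium | COc1cc(OCOC)ccc1[Li] | intermediate
9 | lithium 2-[2-methoxy-4-(methoxymethoxy)phenyl]ethan-1-olate | COc1cc(OCOC)ccc1CC[O-].[Li+] | intermediate
10 | 2-[2-methoxy-4-(methoxymethoxy)phenyl]ethyl methanesulfonate | COc1cc(OCOC)ccc1CCOS(C)(=O)=O | intermediate
11 | 1-(2-bromoethyl)-2-methoxy-4-(methoxymethoxy)benzene | COc1cc(OCOC)ccc1CCBr | intermediate
12 | (E)-{[4,5-bis(methoxymethoxy)-2,3-bis(3-methylbut-2-en-1-yl)phenyl]methylidene}hydrazine | N/N=C/c1cc(OCOC)c(OCOC)c(CC=C(C)C)c1CC=C(C)C | intermediate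
13 | 1-{3-[2-methoxy-4-(methoxymethoxy)phenyl]propyl}-4,5-bis(methoxymethoxy)-2,3-bis(3-methylbut-2-en-1-yl)benzene | COc1cc(OCOC)ccc1CCCc1cc(OCOC)c(OCOC)c(CC=C(C)C)c1CC=C(C)C | intermediate
14 | Kazinol J, 5-[3-(4-hydroxy-2-methoxyphenyl)propyl]-3,4-bis(3-methylbut-2-en-1-yl)benzene-1,2-diol (achiral) | COc1cc(O)ccc1CCCc1cc(O)c(O)c(CC=C(C)C)c1CC=C(C)C | target

**Step count and risk**
Total steps: 8. Longest linear sequence: 6 (steps 1, 2, 3, 4, 7, 8 from vanillin).

The three steps most likely to fail:

Step 7 (hydrazone alkylation). The likely failures are loss of 11 as the styrene (E2 or β-hydride loss), N-alkylation of the hydrazone, or simple reduction of 12 to the methylarene. The fallback keeps the same bond and the same reversed polarity but uses a stoichiometric acyl-anion equivalent. It sets out from 5 and comes back at 13. Aldehyde 5 is condensed with propane-1,3-dithiol (LiBr 0.3 equiv, neat, 75 °C) to 2-[4,5-bis(methoxymethoxy)-2,3-bis(3-methylbut-2-en-1-yl)phenyl]-1,3-dithiane F1. This is deprotonated with n-BuLi (THF, −78 → −30 °C) to {2-[4,5-bis(methoxymethoxy)-2,3-bis(3-methylbut-2-en-1-yl)phenyl]-1,3-dithian-2-yl}lithium F2 and alkylated with 11 (−78 → 0 °C) to 2-[4,5-bis(methoxymethoxy)-2,3-bis(3-methylbut-2-en-1-yl)phenyl]-2-{2-[2-methoxy-4-(methoxymethoxy)phenyl]ethyl}-1,3-dithiane F3. Sulfur is then removed with nickel boride Ni2B made in the flask from NiCl2·6H2O and NaBH4 (MeOH/THF, 0 °C), which gives 13. The trisubstituted prenyl alkenes are the alkene class this reagent reduces most slowly, but some over-reduction is possible.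

Step 4 (double prenylation). The second bromide is flanked on both sides and may not couple, or a 1,1-dimethylallyl isomer may appear. The fallback reverses the roles of arene and prenyl unit for the hindered position. It sets out from 4 and comes back at 5. The Stille reaction is stopped after the first coupling (1.05 equiv stannane, 70 °C; the bromide ortho to the formyl group reacts first) at 3-bromo-4,5-bis(methoxymethoxy)-2-(3-methylbut-2-en-1-yl)benzaldehyde F4. Miyaura borylation (B2pin2, Pd(OAc)2, SPhos, KOAc, dioxane, 90 °C) gives 4,5-bis(methoxymethoxy)-2-(3-methylbut-2-en-1-yl)-3-(4,4,5,5-tetramethyl-1,3,2-dioxaborolan-2-yl)benzaldehyde F5. This boronate is then coupled with 1-bromo-3-methylbut-2-ene as the electrophile (Pd(PPh3)4, K2CO3, THF/H2O, 60 °C), where the aryl group is delivered to the unsubstituted terminus of the allyl–palladium complex, giving 5.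

Step 8 (deprotection). Protic acid may close a 2,2-dimethylchroman ring from the prenyl group next to the freed hydroxyl, and the catechol is air-sensitive. The fallback exchanges the acetals for silyl ethers with no free Brønsted acid. It sets out from 13 and comes back at 14. TMSOTf (6 equiv) and 2,2'-bipyridyl (9 equiv) in CH2Cl2 at 0 °C convert all three methoxymethyl ethers into trimethylsilyl ethers, giving Kazinol J tris(trimethylsilyl) ether F6, which is hydrolysed with water in THF at 20 °C under N2 to 14.

**Further compounds**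
F1 | step 7 | 2-[4,5-bis(methoxymethoxy)-2,3-bis(3-methylbut-2-en-1-yl)phenyl]-1,3-dithiane | C1CSC(SC1)c1cc(OCOC)c(OCOC)c(CC=C(C)C)c1CC=C(C)C
F2 | step 7 | {2-[4,5-bis(methoxymethoxy)-2,3-bis(3-methylbut-2-en-1-yl)phenyl]-1,3-dithian-2-yl}lithium | [Li]C1(SCCCS1)c1cc(OCOC)c(OCOC)c(CC=C(C)C)c1CC=C(C)C
F3 | step 7 | 2-[4,5-bis(methoxymethoxy)-2,3-bis(3-methylbut-2-en-1-yl)phenyl]-2-{2-[2-methoxy-4-(methoxymethoxy)phenyl]ethyl}-1,3-dithiane | COc1cc(OCOC)ccc1CCC1(SCCCS1)c1cc(OCOC)c(OCOC)c(CC=C(C)C)c1CC=C(C)C
F4 | step 4 | 3-bromo-4,5-bis(methoxymethoxy)-2-(3-methylbut-2-en-1-yl)benzaldehyde | O=Cc1cc(OCOC)c(OCOC)c(Br)c1CC=C(C)C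
F5 | step 4 | 4,5-bis(methoxymethoxy)-2-(3-methylbut-2-en-1-yl)-3-(4,4,5,5-tetramethyl-1,3,2-dioxaborolan-2-yl)benzaldehyde | O=Cc1cc(OCOC)c(OCOC)c(B2OC(C)(C)C(C)(C)O2)c1CC=C(C)C
F6 | step 8 | Kazinol J tris(trimethylsilyl) ether | COc1cc(O[Si](C)(C)C)ccc1CCCc1cc(O[Si](C)(C)C)c(O[Si](C)(C)C)c(CC=C(C)C)c1CC=C(C)C
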